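Cuts: the C5 angelate and C1 acetate come off first; ring A (C1, C2, C3, C3a, C7a) is opened at C1–C2 (acyloin retron); C4=CH2 goes back to a ketal-masked ketone; ring B (C3a, C4, C5, C6, C7, C7a) is cut at C7–CH(CH3)2 and C7a–C3a.
Enabling feature: C7 bears the isopropyl group next to C7a, C7a bears the acyl carbon C1, and C3a bears the C3–C2 acyl arm, so ring B is the adduct of a conjugate addition at C7 followed by Michael closure C7a→C3a on an open C1…C2 bis-acceptor chain.
Forward: C4–C7 chain from L-threonate → methyl enoate at C3a → S-ethyl thioenoate at C7 → ring B (key step) → C4 methylene → ring A by acyloin condensation → acetate, angelate, desilylation.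
Stereochemistry: C5 and C6 from the chiral pool; C7 by copper addition anti to C6–O; C7a and C3a by a chair closure; C1 by ketol equilibration; the Z-enoate from angelic acid.

Key step: step 12

Numbering: atoms carry the target numbers throughout, also in open-chain compounds (ring A = C1, C2, C3, C3a, C7a; ring B = C3a, C4, C5, C6, C7, C7a).
Assumption: methyl 3,4-O-isopropylidene-L-threonate (1) is taken as the commercial chiral-pool material; its two carbinol carbons have the L-threo configuration that C5 and C6 require.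

Step 1
Reactants: 1 methyl 3,4-O-isopropylidene-L-threonate
Product: 2 methyl 2-O-(tert-butyldimethylsilyl)-3,4-O-isopropylidene-L-threonate
Conditions: TBSCl, imidazole, DMF, rt
Reagents that add atoms: tert-butyldimethylsilyl chloride, CC(C)(C)[Si](C)(C)Cl
Why: Imidazole-mediated silyl ether formation at the only free hydroxyl, the oxygen that becomes O5, so that O5 carries the more acid-labile of the two silyl groups used and no stereocenter is touched.

Step 2
Reactants: 2 silyl ether ester
Product: 3 2-O-(tert-butyldimethylsilyl)-3,4-O-isopropylidene-L-threonic acid N-methoxy-N-methylamide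
Conditions: MeNH(OMe)·HCl, Al(CH3)3, CH2Cl2, 0 °C → rt
Reagents that add atoms: N,O-dimethylhydroxylamine hydrochloride, CNOC.Cl
Why: Weinreb amidation of the methyl ester with the aluminium amide formed in the flask, a non-basic acyl substitution that should not epimerise the α-silyloxy center or open the acetonide.

Step 3
Reactants: 3 Weinreb amide; 4 vinylmagnesium bromide
Product: 5 vinyl ketone (1R)-1-(tert-butyldimethylsilyloxy)-1-[(4S)-2,2-dimethyl-1,3-dioxolan-4-yl]but-3-en-2-one
Conditions: CH2=CHMgBr, THF, −78 → 0 °C; poured into cold 1 M HCl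
Reagents that add atoms: vinylmagnesium bromide 4, C=C[Mg]Br
Why: Weinreb ketone synthesis stops at single addition of the vinyl Grignard reagent, and the inverse acidic quench keeps the liberated amine from adding to the vinyl ketone.

Step 4
Reactants: 5 vinyl ketone
Product: 6 vinyl dioxolane (C4 ethylene ketal of 5)
Conditions: Me3SiOCH2CH2OSiMe3, Me3SiOTf (cat.), CH2Cl2, −78 → −20 °C; pyridine
Reagents that add atoms: 1,2-bis(trimethylsilyloxy)ethane, C[Si](C)(C)OCCO[Si](C)(C)C
Why: Noyori ketalisation (bis-silyl glycol with catalytic silyl triflate) converts enones to dioxolanes at low temperature without conjugate addition of the glycol and should leave the acetonide and the silyl ether in place.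

Step 5
Reactants: 6 vinyl dioxolane
Product: 8 C4-ketal aldehyde 2-{(R)-(tert-butyldimethylsilyloxy)[(4S)-2,2-dimethyl-1,3-dioxolan-4-yl]methyl}-1,3-dioxolane-2-carbaldehyde, via secondary ozonide 7 (not isolated)
Conditions: O3, CH2Cl2, −78 °C; then PPh3, −78 °C → rt
Reagents that add atoms: ozone, [O-][O+]=O
Why: Ozonolysis of the only alkene with phosphine reduction of the ozonide gives an aldehyde that has no α-hydrogen and so cannot epimerise or enolise.

Step 6
Reactants: 8 ketal aldehyde; 9 trimethyl phosphonoacetate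
Product: 10 methyl (E)-enoate at C3a with the C4 dioxolane (acetonide retained)
Conditions: (MeO)2P(O)CH2CO2Me, NaH, THF, 0 °C → rt
Reagents that add atoms: trimethyl phosphonoacetate 9, COC(=O)CP(=O)(OC)OC
Why: Horner–Wadsworth–Emmons olefination of the non-enolisable aldehyde gives the E-enoate that will be the C3a acceptor, and from here on the conjugated ester makes the C4 dioxolane hard to ionise.

Step 7
Reactants: 10 enoate acetonide
Product: 11 C6/C7 diol
Conditions: AcOH–H2O (4:1), 40 °C
Reagents that add atoms: none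
Why: Acid hydrolysis of the terminal acetonide, selective because the C4 dioxolane is deactivated by the conjugated ester and the neighbouring silyloxy group and secondary silyl ethers tolerate aqueous acetic acid.

Step 8
Reactants: 11 diol
Product: 13 tris-silyl ether (O5 tert-butyldimethylsilyl; O6 triisopropylsilyl; primary O triethylsilyl), via primary triethylsilyl ether 12 (not isolated)
Conditions: Et3SiCl, Et3N, DMAP (cat.), CH2Cl2, −78 °C; then iPr3SiOTf, 2,6-lutidine, −78 → 0 °C
Reagents that add atoms: chlorotriethylsilane, CC[Si](Cl)(CC)CC; triisopropylsilyl trifluoromethanesulfonate, CC(C)[Si](OS(=O)(=O)C(F)(F)F)(C(C)C)C(C)C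
Why: Silylation in two stages in one flask, the silyl chloride taking the primary hydroxyl at low temperature and the silyl triflate then the hindered secondary one, so that O6 carries the most robust silyl group.

Step 9
Reactants: 13 tris-silyl ether
Product: 14 C7 aldehyde (α-triisopropylsilyloxy aldehyde)
Conditions: (COCl)2, DMSO, CH2Cl2, −78 → −30 °C; Et3N, −78 °C → rt
Reagents that add atoms: none
Why: Swern oxidation applied directly to the primary triethylsilyl ether, which the chlorosulfonium reagent cleaves and oxidises while secondary silyl ethers stay, gives the α-silyloxy aldehyde without a separate deprotection.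

Step 10
Reactants: 15 diethylphosphonoacetic acid
Product: 16 S-ethyl 2-(diethoxyphosphoryl)ethanethioate
Conditions: EtSH, DCC, DMAP (cat.), CH2Cl2, 0 °C → rt
Reagents that add atoms: ethanethiol, CCS
Why: Steglich-type carbodiimide coupling of the phosphonoacetic acid with the thiol gives the thioester olefination reagent.

Step 11
Reactants: 14 aldehyde; 16 thioester phosphonate
Product: 17 methyl (2E,5R,6S,7E)-5-(tert-butyldimethylsilyloxy)-4,4-ethylenedioxy-9-(ethylsulfanyl)-9-oxo-6-(triisopropylsilyloxy)nona-2,7-dienoate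
Conditions: LiCl, iPr2NEt, MeCN, 0 °C → rt
Reagents that add atoms: S-ethyl 2-(diethoxyphosphoryl)ethanethioate 16, CCOP(=O)(CC(=O)SCC)OCC
Why: Masamune–Roush variant of the Horner–Wadsworth–Emmons olefination, mild enough not to epimerise the α-silyloxy aldehyde, gives the E-thioenoate, chosen so that the C7 acceptor is much more electrophilic than the C3a enoate.

Step 12
Reactants: 17 thioenoate/enoate chain; 18 isopropylmagnesium chloride
Product: 20 ring-B thioester S-ethyl 10-(tert-butyldimethylsilyloxy)-6-(2-methoxy-2-oxoethyl)-8-(propan-2-yl)-9-(triisopropylsilyloxy)-1,4-dioxaspiro[4.5]decane-7-carbothioate, via magnesium thioester enolate 19 (not isolated)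
Conditions: iPrMgCl (2.4 equiv), CuI (1.2 equiv), THF, −40 °C; 17, −78 → −20 °C; aq. NH4Cl
Reagents that add atoms: isopropylmagnesium chloride 18, CC(C)[Mg]Cl
Why: The diisopropylcuprate made from 18 and CuI transfers isopropyl to C7 of the thioenoate and leaves magnesium thioester enolate 19, whose C7a carbon then adds to C3a of the methyl enoate; this is a conjugate addition followed by an intramolecular Michael addition, the Michael-initiated ring closure known for organocopper reagents and nona-2,7-dienedioates. Ring B closes in the 6-exo-trig mode. C7 is controlled by the C6 stereocenter: copper attacks anti to the C6–O bond with C6–H eclipsing the alkene, the usual anti addition to γ-silyloxy E-acceptors. C7a and C3a are controlled by a chair transition state with isopropyl, the thioester and the CH2CO2CH3 arm equatorial and the two bulky silyloxy groups axial, which gives the 7,7a-trans and 7a,3a-trans relationships needed for the trans ring fusion. The step needs attack at C7 and not at C3a: a thioenoate is far more reactive toward organocopper reagents than an enoate, and C3a in addition sits next to the quaternary dioxolane carbon, which blocks intermolecular attack but not the intramolecular one. Using the cuprate and no free Grignard reagent should spare both carbonyl groups.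

Step 13
Reactants: 20 ring-B thioester
Product: 21 ring-B dimethyl diester (C7a–CO2CH3 and C3a–CH2CO2CH3; C4 dioxolane)
Conditions: NaOCH3, MeOH, 0 °C → rt; aq. NH4Cl
Reagents that add atoms: sodium methoxide, C[O-].[Na+]
Why: Methoxide transesterification of the thioester (acyl substitution) gives the diester needed for ring A, and base cannot erode C7a because its acyl group is already equatorial and trans to both neighbours.

Step 14
Reactants: 21 ketal diester
Product: 22 C4 ketone diester
Conditions: TsOH·H2O (cat.), acetone–H2O (10:1), 45 °C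
Reagents that add atoms: water, O
Why: Acid-catalysed ketal hydrolysis in wet acetone, mild enough for secondary silyl ethers, unveils the C4 ketone whose α-centers C3a and C5 are not at risk under these non-basic conditions.

Step 15
Reactants: 22 ketone diester
Product: 23 C4-methylidene diester
Conditions: Zn, CH2Br2, TiCl4, THF, −40 → 5 °C (aged); then 22, CH2Cl2, 0 °C → rt
Reagents that add atoms: dibromomethane, BrCBr
Why: Takai–Lombardo methylenation, a non-basic zinc–titanium methylene transfer that converts hindered enolisable ketones without epimerisation or β-elimination and ignores esters, is placed before ring A exists so that no second ketone competes.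

Step 16
Reactants: 23 methylidene diester
Product: 25 ketol (1R,3aR,5S,6S,7S,7aR)-5-(tert-butyldimethylsilyloxy)-1-hydroxy-4-methylidene-7-(propan-2-yl)-6-(triisopropylsilyloxy)octahydro-2H-inden-2-one, via bis(trimethylsilyloxy)cyclopentene 24 (not isolated)
Conditions: Na (dispersion), Me3SiCl, toluene, 110 °C; filter, concentrate; then K2CO3 (cat.), MeOH, 0 °C → rt, under argon
Reagents that add atoms: none
Why: Rühlmann acyloin condensation joins the C1 and C2 ester carbons to close five-membered ring A as the bis-silyl enediol ether 24, and methanolysis with base equilibration through the enediol should settle on the ketol with the carbonyl at C2, remote from the trans ring fusion, and the new C1 hydroxyl pseudo-equatorial and cis to C7a–H, the arrangement favoured in D-ring ketols of trans-hydrindane steroids, so that C1 is set under thermodynamic control.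

Step 17
Reactants: 25 ketol
Product: 26 C1 acetate
Conditions: Ac2O, pyridine, DMAP (cat.), CH2Cl2, 0 °C
Reagents that add atoms: acetic anhydride, CC(=O)OC(C)=O
Why: Acetylation (nucleophilic catalysis by 4-dimethylaminopyridine) of the only free hydroxyl fixes the C1 acetate.

Step 18
Reactants: 26 acetate
Product: 27 C5 alcohol (O6 still triisopropylsilyl)
Conditions: camphorsulfonic acid (cat.), MeOH–CH2Cl2 (1:1), 0 °C
Reagents that add atoms: none
Why: Acid-catalysed methanolysis of silyl ethers removes the allylic tert-butyldimethylsilyl group at O5 well before the bulkier triisopropylsilyl group at O6, which is also shielded by the isopropyl-bearing C7.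

Step 19
Reactants: 27 C5 alcohol; 28 angelic acid
Product: 29 C5 angelate (O6 triisopropylsilyl)
Conditions: 2,4,6-Cl3C6H2COCl, Et3N, toluene, rt; then 27, 80 °C
Reagents that add atoms: angelic acid 28, C/C=C(/C)C(=O)O
Why: Yamaguchi esterification through the mixed anhydride without 4-dimethylaminopyridine, the conditions under which the angeloyl group is transferred without Z to E isomerisation to the tiglate.

Step 20
Reactants: 29 silyl-protected angelate
Product: 30 CNP0317011.1
Conditions: HF·pyridine, THF, 0 °C → rt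
Reagents that add atoms: none
Why: Acidic fluoride desilylation removes the last silyl group without touching the acetate, the α-acetoxy ketone or the Z-enoate, and the trans-diaxial O5 and O6 cannot exchange the acyl group.

Compound list
1 | methyl 3,4-O-isopropylidene-L-threonate = methyl (2R)-2-hydroxy-2-[(4S)-2,2-dimethyl-1,3-dioxolan-4-yl]acetate | COC(=O)[C@H](O)[C@@H]1COC(C)(C)O1 | starting material
2 | methyl (2R)-2-(tert-butyldimethylsilyloxy)-2-[(4S)-2,2-dimethyl-1,3-dioxolan-4-yl]acetate | COC(=O)[C@H](O[Si](C)(C)C(C)(C)C)[C@@H]1COC(C)(C)O1 | intermediate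
3 | (2R)-2-(tert-butyldimethylsilyloxy)-2-[(4S)-2,2-dimethyl-1,3-dioxolan-4-yl]-N-methoxy-N-methylacetamide | CON(C)C(=O)[C@H](O[Si](C)(C)C(C)(C)C)[C@@H]1COC(C)(C)O1 | intermediate
4 | vinylmagnesium bromide | C=C[Mg]Br | starting material
5 | (1R)-1-(tert-butyldimethylsilyloxy)-1-[(4S)-2,2-dimethyl-1,3-dioxolan-4-yl]but-3-en-2-one | C=CC(=O)[C@H](O[Si](C)(C)C(C)(C)C)[C@@H]1COC(C)(C)O1 | intermediate
6 | tert-butyl{(R)-[(4S)-2,2-dimethyl-1,3-dioxolan-4-yl](2-ethenyl-1,3-dioxolan-2-yl)methoxy}dimethylsilane | C=CC1(OCCO1)[C@H](O[Si](C)(C)C(C)(C)C)[C@@H]2COC(C)(C)O2 | intermediate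
7 | secondary ozonide of 6 (1,2,4-trioxolane in place of the vinyl group; new ring carbon unassigned) | C1OC(OO1)C2(OCCO2)[C@H](O[Si](C)(C)C(C)(C)C)[C@@H]3COC(C)(C)O3 | intermediate
8 | 2-{(R)-(tert-butyldimethylsilyloxy)[(4S)-2,2-dimethyl-1,3-dioxolan-4-yl]methyl}-1,3-dioxolane-2-carbaldehyde | O=CC1(OCCO1)[C@H](O[Si](C)(C)C(C)(C)C)[C@@H]2COC(C)(C)O2 | intermediate
9 | trimethyl phosphonoacetate | COC(=O)CP(=O)(OC)OC | starting material
10 | methyl (2E)-3-(2-{(R)-(tert-butyldimethylsilyloxy)[(4S)-2,2-dimethyl-1,3-dioxolan-4-yl]methyl}-1,3-dioxolan-2-yl)prop-2-enoate | COC(=O)/C=C/C1(OCCO1)[C@H](O[Si](C)(C)C(C)(C)C)[C@@H]2COC(C)(C)O2 | intermediate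
11 | methyl (2E)-3-{2-[(1R,2S)-1-(tert-butyldimethylsilyloxy)-2,3-dihydroxypropyl]-1,3-dioxolan-2-yl}prop-2-enoate | COC(=O)/C=C/C1(OCCO1)[C@H](O[Si](C)(C)C(C)(C)C)[C@@H](O)CO | intermediate
12 | methyl (2E)-3-{2-[(1R,2S)-1-(tert-butyldimethylsilyloxy)-2-hydroxy-3-(triethylsilyloxy)propyl]-1,3-dioxolan-2-yl}prop-2-enoate | COC(=O)/C=C/C1(OCCO1)[C@H](O[Si](C)(C)C(C)(C)C)[C@@H](O)CO[Si](CC)(CC)CC | intermediate
13 | methyl (2E)-3-{2-[(1R,2S)-1-(tert-butyldimethylsilyloxy)-3-(triethylsilyloxy)-2-(triisopropylsilyloxy)propyl]-1,3-dioxolan-2-yl}prop-2-enoate | COC(=O)/C=C/C1(OCCO1)[C@H](O[Si](C)(C)C(C)(C)C)[C@@H](O[Si](C(C)C)(C(C)C)C(C)C)CO[Si](CC)(CC)CC | intermediate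
14 | methyl (2E)-3-{2-[(1R,2R)-1-(tert-butyldimethylsilyloxy)-3-oxo-2-(triisopropylsilyloxy)propyl]-1,3-dioxolan-2-yl}prop-2-enoate | COC(=O)/C=C/C1(OCCO1)[C@H](O[Si](C)(C)C(C)(C)C)[C@@H](O[Si](C(C)C)(C(C)C)C(C)C)C=O | intermediate
15 | diethylphosphonoacetic acid | CCOP(=O)(CC(=O)O)OCC | starting material
16 | S-ethyl 2-(diethoxyphosphoryl)ethanethioate | CCOP(=O)(CC(=O)SCC)OCC | intermediate
17 | methyl (2E,5R,6S,7E)-5-(tert-butyldimethylsilyloxy)-4,4-ethylenedioxy-9-(ethylsulfanyl)-9-oxo-6-(triisopropylsilyloxy)nona-2,7-dienoate | COC(=O)/C=C/C1(OCCO1)[C@H](O[Si](C)(C)C(C)(C)C)[C@@H](O[Si](C(C)C)(C(C)C)C(C)C)/C=C/C(=O)SCC | intermediate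
18 | isopropylmagnesium chloride | CC(C)[Mg]Cl | starting material
19 | chloromagnesium enolate of the open-chain C7-isopropyl thioester (C3a enoate intact; enolate geometry unassigned) | COC(=O)/C=C/C1(OCCO1)[C@H](O[Si](C)(C)C(C)(C)C)[C@@H](O[Si](C(C)C)(C(C)C)C(C)C)[C@@H](C(C)C)C=C(SCC)O[Mg]Cl | intermediate
20 | S-ethyl 10-(tert-butyldimethylsilyloxy)-6-(2-methoxy-2-oxoethyl)-8-(propan-2-yl)-9-(triisopropylsilyloxy)-1,4-dioxaspiro[4.5]decane-7-carbothioate; C3a/C7a trans, C7a/C7 trans, C7/C6 cis, C6/C5 trans | O1CCOC12[C@H](CC(=O)OC)[C@@H](C(=O)SCC)[C@H](C(C)C)[C@H](O[Si](C(C)C)(C(C)C)C(C)C)[C@H]2O[Si](C)(C)C(C)(C)C | intermediate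
21 | methyl 10-(tert-butyldimethylsilyloxy)-6-(2-methoxy-2-oxoethyl)-8-(propan-2-yl)-9-(triisopropylsilyloxy)-1,4-dioxaspiro[4.5]decane-7-carboxylate; same configuration as 20 | O1CCOC12[C@H](CC(=O)OC)[C@@H](C(=O)OC)[C@H](C(C)C)[C@H](O[Si](C(C)C)(C(C)C)C(C)C)[C@H]2O[Si](C)(C)C(C)(C)C | intermediate
22 | methyl 4-(tert-butyldimethylsilyloxy)-2-(2-methoxy-2-oxoethyl)-3-oxo-6-(propan-2-yl)-5-(triisopropylsilyloxy)cyclohexane-1-carboxylate; 1,2-trans, 1,6-trans, 5,6-cis, 4,5-trans | O=C1[C@H](CC(=O)OC)[C@@H](C(=O)OC)[C@H](C(C)C)[C@H](O[Si](C(C)C)(C(C)C)C(C)C)[C@H]1O[Si](C)(C)C(C)(C)C | intermediate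
23 | methyl 4-(tert-butyldimethylsilyloxy)-2-(2-methoxy-2-oxoethyl)-3-methylidene-6-(propan-2-yl)-5-(triisopropylsilyloxy)cyclohexane-1-carboxylate; same configuration as 22 | C=C1[C@H](CC(=O)OC)[C@@H](C(=O)OC)[C@H](C(C)C)[C@H](O[Si](C(C)C)(C(C)C)C(C)C)[C@H]1O[Si](C)(C)C(C)(C)C | intermediate
24 | (3aR,5S,6S,7S,7aR)-5-(tert-butyldimethylsilyloxy)-4-methylidene-7-(propan-2-yl)-6-(triisopropylsilyloxy)-1,2-bis(trimethylsilyloxy)-3a,4,5,6,7,7a-hexahydro-3H-indene (C1=C2 enediol bis-silyl ether, trans-fused) | C=C1[C@@H]2CC(O[Si](C)(C)C)=C(O[Si](C)(C)C)[C@H]2[C@H](C(C)C)[C@H](O[Si](C(C)C)(C(C)C)C(C)C)[C@H]1O[Si](C)(C)C(C)(C)C | intermediate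
25 | (1R,3aR,5S,6S,7S,7aR)-5-(tert-butyldimethylsilyloxy)-1-hydroxy-4-methylidene-7-(propan-2-yl)-6-(triisopropylsilyloxy)octahydro-2H-inden-2-one | C=C1[C@@H]2CC(=O)[C@H](O)[C@H]2[C@H](C(C)C)[C@H](O[Si](C(C)C)(C(C)C)C(C)C)[C@H]1O[Si](C)(C)C(C)(C)C | intermediate
26 | (1R,3aR,5S,6S,7S,7aR)-5-(tert-butyldimethylsilyloxy)-4-methylidene-2-oxo-7-(propan-2-yl)-6-(triisopropylsilyloxy)octahydro-1H-inden-1-yl acetate | C=C1[C@@H]2CC(=O)[C@H](OC(C)=O)[C@H]2[C@H](C(C)C)[C@H](O[Si](C(C)C)(C(C)C)C(C)C)[C@H]1O[Si](C)(C)C(C)(C)C | intermediate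
27 | (1R,3aR,5S,6S,7S,7aR)-5-hydroxy-4-methylidene-2-oxo-7-(propan-2-yl)-6-(triisopropylsilyloxy)octahydro-1H-inden-1-yl acetate | C=C1[C@@H]2CC(=O)[C@H](OC(C)=O)[C@H]2[C@H](C(C)C)[C@H](O[Si](C(C)C)(C(C)C)C(C)C)[C@H]1O | intermediate
28 | angelic acid, (2Z)-2-methylbut-2-enoic acid | C/C=C(/C)C(=O)O | starting material
29 | (1R,3aR,5S,6S,7S,7aR)-1-acetoxy-4-methylidene-2-oxo-7-(propan-2-yl)-6-(triisopropylsilyloxy)octahydro-1H-inden-5-yl (2Z)-2-methylbut-2-enoate | C=C1[C@@H]2CC(=O)[C@H](OC(C)=O)[C@H]2[C@H](C(C)C)[C@H](O[Si](C(C)C)(C(C)C)C(C)C)[C@H]1OC(=O)/C(C)=C\C | intermediate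
30 | CNP0317011.1, (1R,3aR,5S,6S,7S,7aR)-1-acetoxy-6-hydroxy-4-methylidene-2-oxo-7-(propan-2-yl)octahydro-1H-inden-5-yl (2Z)-2-methylbut-2-enoate | C=C1[C@@H]2CC(=O)[C@H](OC(C)=O)[C@H]2[C@H](C(C)C)[C@H](O)[C@H]1OC(=O)/C(C)=C\C | target

Total step count: 20.
Longest linear sequence: 19 steps (steps 1–9 and 11–20; step 10 makes the olefination reagent for step 11).

Steps most likely to fail

Step 12. Site selectivity between the two acceptors may be lost, or the thioester enolate may expel ethanethiolate (ketene formation) or be quenched before it closes onto the shielded C3a carbon. The fallback sets out from 17 and comes back at 20. The copper addition is run with Me3SiCl present at −78 °C (iPrMgCl, CuI, Me3SiCl, THF), which traps the enolate as soon as it forms. After hydrolytic work-up the open-chain C7-isopropyl thioester F1 is isolated. Ring B is then closed in a separate step by deprotonating the thioester with LiN(SiMe3)2 (THF, −78 → −20 °C); the intramolecular Michael addition under these conditions can equilibrate to the all-equatorial product 20.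

Step 16. The two ketol regioisomers may equilibrate incompletely, C7a may epimerise through the C1-keto tautomer, or sodium may over-reduce the esters. The fallback sets out from 23 and comes back at 25. Both esters are reduced with LiAlH4 to the diol F2, which is oxidised under Swern conditions to the dialdehyde F3. Ring A is then closed by an intramolecular benzoin reaction with a thiazolium-derived carbene (3-benzyl-5-(2-hydroxyethyl)-4-methylthiazolium chloride, Et3N, EtOH). The unhindered C2 aldehyde should form the acyl anion equivalent and add to the C1 aldehyde, giving the C2-keto C1-hydroxy ketol 25 under mild base without sodium.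

Step 4. Conjugate addition of the glycol to the vinyl ketone, or its polymerisation, may outrun ketalisation of the hindered α-silyloxy carbonyl. The fallback sets out from 3 and comes back at 6. LiC≡CSiMe3 is added to Weinreb amide 3 to give the silyl ynone F4, whose β-carbon is blocked by silicon. Ketalisation under the same bis-silyl glycol conditions gives the alkynyl dioxolane F5. K2CO3 in MeOH removes the silyl group to give the terminal alkyne F6, and semi-hydrogenation (H2, Pd/CaCO3 poisoned with Pb(OAc)2, quinoline) gives vinyl dioxolane 6.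

Further compounds
F1 | step 12 | methyl (2E,5R,6S,7R)-5-(tert-butyldimethylsilyloxy)-4,4-ethylenedioxy-9-(ethylsulfanyl)-9-oxo-7-(propan-2-yl)-6-(triisopropylsilyloxy)non-2-enoate (open-chain conjugate adduct) | COC(=O)/C=C/C1(OCCO1)[C@H](O[Si](C)(C)C(C)(C)C)[C@@H](O[Si](C(C)C)(C(C)C)C(C)C)[C@@H](C(C)C)CC(=O)SCC
F2 | step 16 | ring-B diol: C7a–CH2OH and C3a–CH2CH2OH on the 4-methylidene-5-(tert-butyldimethylsilyloxy)-6-(triisopropylsilyloxy)-7-isopropylcyclohexane of 23 | C=C1[C@H](CCO)[C@@H](CO)[C@H](C(C)C)[C@H](O[Si](C(C)C)(C(C)C)C(C)C)[C@H]1O[Si](C)(C)C(C)(C)C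
F3 | step 16 | ring-B dialdehyde: C7a–CHO and C3a–CH2CHO, otherwise as F2 | C=C1[C@H](CC=O)[C@@H](C=O)[C@H](C(C)C)[C@H](O[Si](C(C)C)(C(C)C)C(C)C)[C@H]1O[Si](C)(C)C(C)(C)C
F4 | step 4 | (1R)-1-(tert-butyldimethylsilyloxy)-1-[(4S)-2,2-dimethyl-1,3-dioxolan-4-yl]-4-(trimethylsilyl)but-3-yn-2-one | C[Si](C)(C)C#CC(=O)[C@H](O[Si](C)(C)C(C)(C)C)[C@@H]1COC(C)(C)O1
F5 | step 4 | ethylene ketal of F4 (2-[2-(trimethylsilyl)ethynyl]-1,3-dioxolane) | C[Si](C)(C)C#CC1(OCCO1)[C@H](O[Si](C)(C)C(C)(C)C)[C@@H]2COC(C)(C)O2
F6 | step 4 | terminal alkyne: 2-ethynyl-1,3-dioxolane analogue of 6 | C#CC1(OCCO1)[C@H](O[Si](C)(C)C(C)(C)C)[C@@H]2COC(C)(C)O2
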